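**Strategy.** In the 1,2-dioxane (O1, O2, C3–C6) the hemiketal carbon C3 and the tertiary peroxide carbon C6 are separated only by C4 and C5, so a retrosynthetic C3–C6 bond contracts the ring to a cyclobutanol. One aerobic, Co(acac)2-mediated operation breaks that bond, places O2 on C6 and closes the hydroperoxide onto the freed C3 ketone, giving the ring, both C–O bonds and both oxygenated stereocentres. The precursor is a tert-butyl (1-hydroxycyclobutyl)acetate that already carries the C4 methyl group in its final (R) configuration, together with the C6 methyl group and the (R)-2-methyl-10-phenyldecyl chain. It is built from (R)-citronellal by a spiroannulation and an auxiliary-controlled methylation.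

Key step: step 12

Numbering: cyclobutane C1 (carbinol) becomes dioxane C3, C2 (quaternary) becomes C6, C3 becomes C5, and C4 (CHMe) becomes C4.

Assumption: in the ring-opened tautomer C4 is the γ-carbon of a β-keto ester and is not expected to epimerise under conditions a peroxide survives. Its (R) configuration is therefore installed before the ring expansion, while cyclobutane C1 and C2 are carried as mixtures because the key step erases both.

**Route**

Step 1
Reactants: 1 (R)-citronellal
Product: 2 (4R)-4,8-dimethylnon-7-en-2-ol (C2 epimers)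
Conditions: MeMgBr, Et2O, 0 °C; H2O quench
Reagents that add atoms: methylmagnesium bromide, C[Mg]Br
Why: Grignard addition to the aldehyde is fast at 0 °C and leaves the trisubstituted alkene and the existing stereocentre (β to the carbonyl) untouched; the new carbinol centre is uncontrolled and is erased by the oxidation in step 6.

Step 2
Reactants: 2 (4R)-4,8-dimethylnon-7-en-2-ol
Product: 4 (4R)-6-hydroxy-4-methylheptanal, via secondary ozonide 3 (not isolated)
Conditions: O3, CH2Cl2, −78 °C; then Me2S, −78 °C → rt
Reagents that add atoms: ozone, [O-][O+]=O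
Why: Ozonolysis with reductive work-up cleaves the electron-rich trisubstituted alkene to the aldehyde and acetone, and the free secondary alcohol is inert to ozone at −78 °C.

Step 3
Reactants: 5 (5-bromopentyl)benzene; 6 triphenylphosphine
Product: 7 (5-phenylpentyl)triphenylphosphonium bromide
Conditions: MeCN, reflux
Reagents that add atoms: none
Why: SN2 quaternisation of triphenylphosphine by a primary alkyl bromide gives the Wittig salt.

Step 4
Reactants: 4 (4R)-6-hydroxy-4-methylheptanal; 7 (5-phenylpentyl)triphenylphosphonium bromide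
Product: 9 (4R,7Z)-4-methyl-12-phenyldodec-7-en-2-ol (Z isomer expected to predominate), via phosphorus ylide 8 (not isolated)
Conditions: NaHMDS, THF, 0 °C; then 4, −78 °C → rt (ylide in excess)
Reagents that add atoms: none
Why: Wittig olefination with an unstabilised ylide takes the aldehyde chemoselectively; the ylide is too weak a base to be consumed by the secondary alcohol, and the alkene geometry is irrelevant because the double bond is hydrogenated next.

Step 5
Reactants: 9 (4R,7Z)-4-methyl-12-phenyldodec-7-en-2-ol
Product: 10 (4R)-4-methyl-12-phenyldodecan-2-ol (C2 epimers)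
Conditions: H2 (1 atm), Pd/C, EtOAc, rt
Reagents that add atoms: none
Why: Heterogeneous catalytic hydrogenation saturates the disubstituted alkene without touching the arene or the non-benzylic alcohol.

Step 6
Reactants: 10 (4R)-4-methyl-12-phenyldodecan-2-ol
Product: 11 (4R)-4-methyl-12-phenyldodecan-2-one
Conditions: TEMPO (cat.), KBr (cat.), NaOCl, NaHCO3, CH2Cl2/H2O, 0 °C
Reagents that add atoms: none
Why: Anelli oxidation (oxoammonium salt from TEMPO and hypochlorite) converts the secondary alcohol into the methyl ketone; the stereocentre is β to the carbonyl and not at risk.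

Step 7
Reactants: 11 (4R)-4-methyl-12-phenyldodecan-2-one; 12 cyclopropyldiphenylsulfonium tetrafluoroborate
Product: 15 2-methyl-2-[(2R)-2-methyl-10-phenyldecyl]cyclobutan-1-one (C2 epimers), via sulfonium cyclopropylide 13 (not isolated), via oxaspiropentane 14 (not isolated)
Conditions: KOH, DMSO, rt; then aq. HBF4, Et2O, rt
Reagents that add atoms: none
Why: Trost spiroannulation: the cyclopropylide, formed reversibly by KOH in DMSO, adds to the ketone and closes to the oxaspiropentane, whose acid-induced cyclopropylcarbinyl-to-cyclobutyl shift gives the cyclobutanone with the former carbonyl carbon as quaternary C2; this centre forms without control and is destroyed in step 12.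

Step 8
Reactants: 15 2-methyl-2-[(2R)-2-methyl-10-phenyldecyl]cyclobutan-1-one; 16 (S)-1-amino-2-(methoxymethyl)pyrrolidine (SAMP)
Product: 17 (2S)-2-(methoxymethyl)-N-[2-methyl-2-[(2R)-2-methyl-10-phenyldecyl]cyclobutylidene]pyrrolidin-1-amine
Conditions: TsOH (cat.), cyclohexane, reflux (Dean–Stark)
Reagents that add atoms: none
Why: Acid-catalysed hydrazone condensation, helped by the strain-enhanced electrophilicity of the cyclobutanone; the amino nitrogen should settle anti to the quaternary C2.

Step 9
Reactants: 17 SAMP hydrazone of the cyclobutanone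
Product: 19 (2S)-N-[(4R)-2,4-dimethyl-2-[(2R)-2-methyl-10-phenyldecyl]cyclobutylidene]-2-(methoxymethyl)pyrrolidin-1-amine, via lithium azaenolate 18 (not isolated)
Conditions: LDA, THF, −78 → 0 °C; then MeI, −100 °C → rt
Reagents that add atoms: iodomethane, CI
Why: Enders SAMP-hydrazone alkylation: LDA deprotonates the only enolisable position (C4), and the lithium azaenolate, chelated by the methoxymethyl arm, is methylated on one face under reagent control, which for cyclic ketone SAMP hydrazones gives the (R)-α-methyl centre whatever the C2 configuration.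

Step 10
Reactants: 19 methylated SAMP hydrazone
Product: 20 (4R)-2,4-dimethyl-2-[(2R)-2-methyl-10-phenyldecyl]cyclobutan-1-one (C2 epimers)
Conditions: sat. aq. oxalic acid, Et2O, rt
Reagents that add atoms: water, O
Why: Mild two-phase hydrazone hydrolysis with oxalic acid releases the ketone without epimerising the α-methyl centre and allows the auxiliary to be recovered.

Step 11
Reactants: 20 (4R)-2,4-dimethyl-2-[(2R)-2-methyl-10-phenyldecyl]cyclobutan-1-one; 21 tert-butyl bromoacetate
Product: 23 tert-butyl 2-[(4R)-1-hydroxy-2,4-dimethyl-2-[(2R)-2-methyl-10-phenyldecyl]cyclobutyl]acetate (C1 and C2 epimers), via Reformatsky reagent 22 (not isolated)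
Conditions: Zn (TMSCl-activated), THF, 40 °C; then 20, 0 °C → rt; aqueous work-up
Reagents that add atoms: none
Why: Reformatsky addition: the weakly basic zinc enolate adds to the strained, electrophilic cyclobutanone without enolising C4; the new carbinol centre C1 is uncontrolled and is erased in step 12.

Step 12
Reactants: 23 tert-butyl 2-[(4R)-1-hydroxy-2,4-dimethyl-2-[(2R)-2-methyl-10-phenyldecyl]cyclobutyl]acetate
Product: 25 tert-butyl 2-[(3S,4R,6S)-3-hydroxy-4,6-dimethyl-6-[(2R)-2-methyl-10-phenyldecyl]-1,2-dioxan-3-yl]acetate, via open-chain hydroperoxy ketone 24 (not isolated)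
Conditions: Co(acac)2 (20 mol %), O2 (1 atm), CH2Cl2, rt; chromatographic (HPLC) separation of the C6 epimer
Reagents that add atoms: dioxygen, O=O
Why: The tertiary alcohol binds cobalt that O2 has raised to the trivalent state, Co–O homolysis gives the cyclobutyloxy radical, and strain-driven β-scission breaks C1–C2 (dioxane C3–C6); triplet O2 then adds at C6, and the peroxyl radical is taken up by divalent cobalt and released as hydroperoxide 24 by exchange with the next molecule of alcohol. This is the known cobalt- or manganese-acetylacetonate aerobic ring expansion of cyclobutanols to 1,2-dioxan-3-ols. The C6–O1 bond is made in the radical capture, and the ring closes through O2–C3 by a reversible 6-exo-trig hemiketalisation of the OOH group onto the new ketone. C3 is set thermodynamically: ring–chain tautomerism should settle on the chair with axial (anomeric) OH, equatorial CH2CO2tBu and equatorial C4 methyl, which is (3S) beside the preset (4R) centre. C6 is not controlled, because O2 meets a planar acyclic radical, so 25 and its (6R) epimer are expected in similar amounts and must be separated. The selectivity the step needs is the direction of β-scission, secured by the quaternary cyclobutane C2 (tertiary radical, against a secondary one from C1–C4 cleavage), while C4 takes no part in the radical events.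

Step 13
Reactants: 25 tert-butyl 2-[(3S,4R,6S)-3-hydroxy-4,6-dimethyl-6-[(2R)-2-methyl-10-phenyldecyl]-1,2-dioxan-3-yl]acetate
Product: 26 2-[(3S,4R,6S)-3-hydroxy-4,6-dimethyl-6-[(2R)-2-methyl-10-phenyldecyl]-1,2-dioxan-3-yl]acetic acid
Conditions: CF3CO2H/CH2Cl2 (1:4), 0 °C, short reaction time
Reagents that add atoms: none
Why: Acidolysis of the tert-butyl ester through the tert-butyl cation (lost as isobutene) frees the acid; the dialkyl peroxide should tolerate brief cold acid and the hemiketal, if ionised, re-forms on aqueous work-up, so the ring and all four stereocentres should survive.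

**Compound list**

1 | (R)-citronellal | C[C@H](CCC=C(C)C)CC=O | starting material
2 | (4R)-4,8-dimethylnon-7-en-2-ol (C2 epimers) | C[C@H](CCC=C(C)C)CC(C)O | intermediate
3 | (4R)-6-(5,5-dimethyl-1,2,4-trioxolan-3-yl)-4-methylhexan-2-ol (secondary ozonide) | C[C@H](CCC1OOC(C)(C)O1)CC(C)O | intermediate (not isolated)
4 | (4R)-6-hydroxy-4-methylheptanal | C[C@H](CCC=O)CC(C)O | intermediate
5 | (5-bromopentyl)benzene | BrCCCCCc1ccccc1 | starting material
6 | triphenylphosphine | c1ccc(cc1)P(c1ccccc1)c1ccccc1 | starting material
7 | (5-phenylpentyl)triphenylphosphonium bromide | [Br-].c1ccc(cc1)CCCCC[P+](c1ccccc1)(c1ccccc1)c1ccccc1 | intermediate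
8 | (5-phenylpentylidene)triphenylphosphorane | c1ccc(cc1)CCCCC=P(c1ccccc1)(c1ccccc1)c1ccccc1 | intermediate (not isolated)
9 | (4R,7Z)-4-methyl-12-phenyldodec-7-en-2-ol | C[C@H](CC/C=C\CCCCc1ccccc1)CC(C)O | intermediate
10 | (4R)-4-methyl-12-phenyldodecan-2-ol (C2 epimers) | C[C@H](CCCCCCCCc1ccccc1)CC(C)O | intermediate
11 | (4R)-4-methyl-12-phenyldodecan-2-one | C[C@H](CCCCCCCCc1ccccc1)CC(C)=O | intermediate
12 | cyclopropyldiphenylsulfonium tetrafluoroborate | F[B-](F)(F)F.c1ccc(cc1)[S+](C1CC1)c1ccccc1 | starting material
13 | diphenylsulfonium cyclopropylide | c1ccc(cc1)[S+]([C-]1CC1)c1ccccc1 | intermediate (not isolated)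
14 | 2-methyl-2-[(2R)-2-methyl-10-phenyldecyl]-1-oxaspiro[2.2]pentane | C[C@H](CCCCCCCCc1ccccc1)CC1(C)OC12CC2 | intermediate (not isolated)
15 | 2-methyl-2-[(2R)-2-methyl-10-phenyldecyl]cyclobutan-1-one (C2 epimers) | C[C@H](CCCCCCCCc1ccccc1)CC1(C)CCC1=O | intermediate
16 | (S)-1-amino-2-(methoxymethyl)pyrrolidine (SAMP) | COC[C@@H]1CCCN1N | starting material
17 | (2S)-2-(methoxymethyl)-N-[2-methyl-2-[(2R)-2-methyl-10-phenyldecyl]cyclobutylidene]pyrrolidin-1-amine | C[C@H](CCCCCCCCc1ccccc1)CC1(C)CCC1=NN1CCC[C@H]1COC | intermediate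
18 | lithium azaenolate of 17 | C[C@H](CCCCCCCCc1ccccc1)CC1(C)CC=C1N([Li])N1CCC[C@H]1COC | intermediate (not isolated)
19 | (2S)-N-[(4R)-2,4-dimethyl-2-[(2R)-2-methyl-10-phenyldecyl]cyclobutylidene]-2-(methoxymethyl)pyrrolidin-1-amine | C[C@H](CCCCCCCCc1ccccc1)CC1(C)C[C@@H](C)C1=NN1CCC[C@H]1COC | intermediate
20 | (4R)-2,4-dimethyl-2-[(2R)-2-methyl-10-phenyldecyl]cyclobutan-1-one (C2 epimers) | C[C@H](CCCCCCCCc1ccccc1)CC1(C)C[C@@H](C)C1=O | intermediate
21 | tert-butyl bromoacetate | CC(C)(C)OC(=O)CBr | starting material
22 | bromo(2-tert-butoxy-2-oxoethyl)zinc (Reformatsky reagent) | CC(C)(C)OC(=O)C[Zn]Br | intermediate (not isolated)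
23 | tert-butyl 2-[(4R)-1-hydroxy-2,4-dimethyl-2-[(2R)-2-methyl-10-phenyldecyl]cyclobutyl]acetate (C1 and C2 epimers) | C[C@H](CCCCCCCCc1ccccc1)CC1(C)C[C@@H](C)C1(O)CC(=O)OC(C)(C)C | intermediate
24 | tert-butyl (4R,8R)-6-hydroperoxy-4,6,8-trimethyl-3-oxo-16-phenylhexadecanoate (C6 epimers) | C[C@H](CCCCCCCCc1ccccc1)CC(C)(OO)C[C@@H](C)C(=O)CC(=O)OC(C)(C)C | intermediate (not isolated)
25 | tert-butyl 2-[(3S,4R,6S)-3-hydroxy-4,6-dimethyl-6-[(2R)-2-methyl-10-phenyldecyl]-1,2-dioxan-3-yl]acetate | C[C@H](CCCCCCCCc1ccccc1)C[C@@]1(C)C[C@@H](C)[C@](O)(CC(=O)OC(C)(C)C)OO1 | intermediate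
26 | 2-[(3S,4R,6S)-3-hydroxy-4,6-dimethyl-6-[(2R)-2-methyl-10-phenyldecyl]-1,2-dioxan-3-yl]acetic acid | C[C@H](CCCCCCCCc1ccccc1)C[C@@]1(C)C[C@@H](C)[C@](O)(CC(=O)O)OO1 | target

**Step count**

Total: 13 steps. Longest linear sequence: 12 steps (steps 1, 2 and 4–13 from (R)-citronellal); step 3 is a one-step side branch.

**Steps most likely to fail**

Step 12. What may go wrong: unselective capture of O2 at the planar C6 radical (inherent, so half the material is the wrong epimer), misdirected β-scission toward C4 or the acetate arm, or stalling of the cobalt cycle. Fallback: separate ring opening from oxygenation, setting out from 23 and returning at 25.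
- An NBS-mediated ring-opening bromination (hν, CH2Cl2; alkoxy-radical β-scission with bromine-atom transfer) would open the same C1–C2 bond to tert-butyl (4R,8R)-6-bromo-4,6,8-trimethyl-3-oxo-16-phenylhexadecanoate F1.
- DBU would eliminate HBr to tert-butyl (4R,8R)-4,8-dimethyl-6-methylidene-3-oxo-16-phenylhexadecanoate F2; double-bond isomers at C6 serve equally.
- Isayama–Mukaiyama hydroperoxysilylation (Co(acac)2, O2, Et3SiH) would give the Markovnikov silyl peroxide tert-butyl (4R,8R)-4,6,8-trimethyl-3-oxo-16-phenyl-6-(triethylsilylperoxy)hexadecanoate F3.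
- TBAF/AcOH would release hydroperoxide 24, which closes to 25.
- The C6 epimers would still have to be separated.

Step 9. What may go wrong: poor conversion of the hindered four-membered azaenolate, or weak facial discrimination at C4. Fallback: give up reagent control, setting out from 15 and returning at 25.
- Direct methylation of the kinetic enolate (LDA, THF, −78 °C; MeI) would give 2,4-dimethyl-2-[(2R)-2-methyl-10-phenyldecyl]cyclobutan-1-one F4 as all ring stereoisomers.
- Reformatsky addition of 21 would give tert-butyl 2-[1-hydroxy-2,4-dimethyl-2-[(2R)-2-methyl-10-phenyldecyl]cyclobutyl]acetate F5, likewise a mixture.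
- The aerobic ring expansion of step 12 would then give 25 among four hemiketal diastereomers, from which it would be isolated by HPLC.

Step 13. What may go wrong: acid-promoted loss of water from the hemiketal to an alkylidene dioxane, ring opening followed by decarboxylation of the β-keto acid, or heterolysis of the O–O bond. Fallback: an ester released by fluoride instead of acid, setting out from 20 and returning at 26.
- Reformatsky addition of 2-(trimethylsilyl)ethyl bromoacetate would give 2-(trimethylsilyl)ethyl 2-[(4R)-1-hydroxy-2,4-dimethyl-2-[(2R)-2-methyl-10-phenyldecyl]cyclobutyl]acetate F6.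
- The same aerobic ring expansion and epimer separation would give 2-(trimethylsilyl)ethyl 2-[(3S,4R,6S)-3-hydroxy-4,6-dimethyl-6-[(2R)-2-methyl-10-phenyldecyl]-1,2-dioxan-3-yl]acetate F7.
- Tris(dimethylamino)sulfonium difluorotrimethylsilicate (or TBAF buffered with AcOH) in DMF at 0 °C would cleave the ester by β-elimination and give 26.
- Neither peroxide carbon bears hydrogen, so base-induced Kornblum–DeLaMare cleavage is excluded.

**Further compounds**

F1 | step 12 | tert-butyl (4R,8R)-6-bromo-4,6,8-trimethyl-3-oxo-16-phenylhexadecanoate (C6 epimers) | C[C@H](CCCCCCCCc1ccccc1)CC(C)(Br)C[C@@H](C)C(=O)CC(=O)OC(C)(C)C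
F2 | step 12 | tert-butyl (4R,8R)-4,8-dimethyl-6-methylidene-3-oxo-16-phenylhexadecanoate | C[C@H](CCCCCCCCc1ccccc1)CC(=C)C[C@@H](C)C(=O)CC(=O)OC(C)(C)C
F3 | step 12 | tert-butyl (4R,8R)-4,6,8-trimethyl-3-oxo-16-phenyl-6-(triethylsilylperoxy)hexadecanoate (C6 epimers) | C[C@H](CCCCCCCCc1ccccc1)CC(C)(OO[Si](CC)(CC)CC)C[C@@H](C)C(=O)CC(=O)OC(C)(C)C
F4 | step 9 | 2,4-dimethyl-2-[(2R)-2-methyl-10-phenyldecyl]cyclobutan-1-one (all ring stereoisomers) | C[C@H](CCCCCCCCc1ccccc1)CC1(C)CC(C)C1=O
F5 | step 9 | tert-butyl 2-[1-hydroxy-2,4-dimethyl-2-[(2R)-2-methyl-10-phenyldecyl]cyclobutyl]acetate (all ring stereoisomers) | C[C@H](CCCCCCCCc1ccccc1)CC1(C)CC(C)C1(O)CC(=O)OC(C)(C)C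
F6 | step 13 | 2-(trimethylsilyl)ethyl 2-[(4R)-1-hydroxy-2,4-dimethyl-2-[(2R)-2-methyl-10-phenyldecyl]cyclobutyl]acetate (C1 and C2 epimers) | C[C@H](CCCCCCCCc1ccccc1)CC1(C)C[C@@H](C)C1(O)CC(=O)OCC[Si](C)(C)C
F7 | step 13 | 2-(trimethylsilyl)ethyl 2-[(3S,4R,6S)-3-hydroxy-4,6-dimethyl-6-[(2R)-2-methyl-10-phenyldecyl]-1,2-dioxan-3-yl]acetate | C[C@H](CCCCCCCCc1ccccc1)C[C@@]1(C)C[C@@H](C)[C@](O)(CC(=O)OCC[Si](C)(C)C)OO1
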